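The route rests on disconnecting the C5–C6 bond of ring B. Because C5 is quaternary and bonded both to the C14 methyl and to C6 of ring B, these two substituents are traced back to a single exocyclic C5=C14 methylene on ring A. Hydrogen-atom transfer from an iron hydride turns C14 into the methyl, and the tertiary C5 radical closes ring B on C6 of an enone (6-endo), fixing the C5 methyl cis to the C4 methyl in one operation. The precursor is an enantiopure ring A methylenecyclohexane (C3 silyl ether, C4 methyl) whose C10 carries, trans to the C4 methyl, the C9–C8(=O)–C7(=C6H2)–C11 arm. Dehydrogenation to the C6=C7, C9=C10 dienone, desilylation and C3 acylation finish the synthesis.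

Key step: step 12

Remark on numbering: eremophilane numbering is used; ring A = C1–C5 and C10, ring B = C5–C10, C11 = carbinol carbon on C7, C14 = methyl on C5, C15 = methyl on C4, oxygen on C3.
Remark on the chemistry: (2Z)-2-methyl-3-(methylsulfanyl)prop-2-enoic acid is assumed not to be a catalogue compound and is made in steps 15–17; LiN(iPr)2 and t-BuLi are used as commercial solutions.
Remark on the chemistry: C7 of compound 23 is drawn as one epimer; either epimer serves, because C7 becomes sp2 in step 13.

Step 1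
Reactants: 1 2-methylcyclohex-2-en-1-one
Product: 2 (1R)-2-methylcyclohex-2-en-1-ol
Conditions: (S)-Me-CBS oxazaborolidine (10 mol%), BH3·SMe2, THF, −20 °C; MeOH quench
Reagents that add atoms: none
Why: Corey–Bakshi–Shibata reduction, in which the oxazaborolidine–borane complex binds the carbonyl with the 2-methylvinyl flank as the large group and delivers hydride to one face only (1,2-reduction), which should give the R carbinol that later steers the hydroboration.

Step 2
Reactants: 2 (1R)-2-methylcyclohex-2-en-1-ol
Product: 3 ({[(1R)-2-methylcyclohex-2-en-1-yl]oxy}methyl)benzene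
Conditions: NaH, BnBr, Bu4NI (cat.), THF, 0 °C → rt
Reagents that add atoms: benzyl bromide, BrCc1ccccc1
Why: Williamson etherification masks the auxiliary carbinol with a group that survives hydroboration and silylation and can later be removed by hydrogenolysis without touching a silyl ether; no stereocentre is formed.

Step 3
Reactants: 3 ({[(1R)-2-methylcyclohex-2-en-1-yl]oxy}methyl)benzene
Product: 5 (1R,2S,3R)-3-(benzyloxy)-2-methylcyclohexan-1-ol, via alkylborane 4 (not isolated)
Conditions: BH3·THF, THF, 0 °C → rt; then NaOH, H2O2, 0 °C → rt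
Reagents that add atoms: hydrogen peroxide, OO
Why: Brown hydroboration–oxidation, in which boron goes to the less substituted alkene carbon (future C3) and hydrogen to the methyl-bearing carbon (future C4) in a syn addition on the face anti to the allylic benzyloxy group, so the new hydroxyl is trans to the methyl and both C3 and C4 are set; the C–B bond is oxidised with retention.

Step 4
Reactants: 5 (1R,2S,3R)-3-(benzyloxy)-2-methylcyclohexan-1-ol
Product: 6 {[(1R,2R,3R)-3-(benzyloxy)-2-methylcyclohexyl]oxy}(tert-butyl)dimethylsilane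
Conditions: TBSCl, imidazole, DMF, rt
Reagents that add atoms: tert-butyldimethylsilyl chloride, CC(C)(C)[Si](C)(C)Cl
Why: Standard silylation of an equatorial secondary alcohol installs the C3 protecting group that is carried to the end; no stereocentre is touched.

Step 5
Reactants: 6 {[(1R,2R,3R)-3-(benzyloxy)-2-methylcyclohexyl]oxy}(tert-butyl)dimethylsilane
Product: 7 (1R,2R,3R)-3-{[tert-butyl(dimethyl)silyl]oxy}-2-methylcyclohexan-1-ol
Conditions: H2 (1 atm), Pd/C, EtOAc, rt
Reagents that add atoms: none
Why: Catalytic hydrogenolysis cleaves only the benzylic C–O bond, leaving the silyl ether and all stereocentres untouched.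

Step 6
Reactants: 7 (1R,2R,3R)-3-{[tert-butyl(dimethyl)silyl]oxy}-2-methylcyclohexan-1-ol
Product: 8 (2S,3R)-3-{[tert-butyl(dimethyl)silyl]oxy}-2-methylcyclohexan-1-one
Conditions: Dess–Martin periodinane, NaHCO3, CH2Cl2, 0 °C → rt
Reagents that add atoms: none
Why: Dess–Martin oxidation under bicarbonate buffer converts the auxiliary carbinol into the C5 ketone under neutral conditions that should neither enolise C4 nor eliminate the β-silyloxy group, so the trans C3/C4 relationship is kept.

Step 7
Reactants: 8 (2S,3R)-3-{[tert-butyl(dimethyl)silyl]oxy}-2-methylcyclohexan-1-one; 9 2-bromo-N-methoxy-N-methylacetamide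
Product: 11 N-methoxy-N-methyl-2-[(1R,3S,4R)-4-{[tert-butyl(dimethyl)silyl]oxy}-3-methyl-2-oxocyclohexyl]acetamide, via lithium enolate 10 (not isolated)
Conditions: LiN(iPr)2, THF, −78 °C; then 9, DMPU, −78 → −40 °C; aq. NH4Cl at −78 °C
Reagents that add atoms: none
Why: Kinetic enolate alkylation, in which the amide base removes the unhindered C10 proton and the enolate is alkylated by the activated α-bromo amide along the axial trajectory that avoids a syn-axial clash with the C4 methyl, which should place the C9–C8 arm trans to that methyl (C10 R) and deliver the Weinreb amide directly.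

Step 8
Reactants: 11 N-methoxy-N-methyl-2-[(1R,3S,4R)-4-{[tert-butyl(dimethyl)silyl]oxy}-3-methyl-2-oxocyclohexyl]acetamide
Product: 12 2-[(1R,3R,4R)-4-{[tert-butyl(dimethyl)silyl]oxy}-3-methyl-2-methylidenecyclohexyl]-N-methoxy-N-methylacetamide
Conditions: Zn, CH2Br2, TiCl4, THF/CH2Cl2, 0 °C → rt
Reagents that add atoms: dibromomethane, BrCBr
Why: Takai–Lombardo methylenation uses a non-basic zinc–titanium methylene reagent that converts hindered, enolisable ketones into exocyclic alkenes without epimerising the α-centres C4 and C10 and does not attack amide carbonyls.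

Step 9
Reactants: 13 acetone; 14 bromoethene
Product: 16 3-bromo-2-methylbut-3-en-2-ol, via 1-bromo-1-lithioethene 15 (not isolated)
Conditions: 14, LiN(iPr)2, THF/Et2O/pentane (4:1:1), −110 °C; then 13, −110 → −78 °C; aq. NH4Cl
Reagents that add atoms: none
Why: Carbonyl 1,2-addition of an α-lithiated vinyl bromide generated by deprotonation at very low temperature gives the 2-bromoallylic tertiary alcohol with the bromine position fixed by construction, so no Markovnikov selectivity has to be relied on.

Step 10
Reactants: 16 3-bromo-2-methylbut-3-en-2-ol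
Product: 17 [(3-bromo-2-methylbut-3-en-2-yl)oxy]triethylsilane
Conditions: TESOTf, 2,6-lutidine, CH2Cl2, −78 → 0 °C
Reagents that add atoms: triethylsilyl trifluoromethanesulfonate, CC[Si](CC)(CC)OS(=O)(=O)C(F)(F)F
Why: Silylation with a silyl triflate and a hindered pyridine base is the standard way to cap a tertiary alcohol, and the ether prevents retro-aldol loss of acetone from C11 later on.

Step 11
Reactants: 17 [(3-bromo-2-methylbut-3-en-2-yl)oxy]triethylsilane; 12 2-[(1R,3R,4R)-4-{[tert-butyl(dimethyl)silyl]oxy}-3-methyl-2-methylidenecyclohexyl]-N-methoxy-N-methylacetamide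
Product: 20 1-[(1R,3R,4R)-4-{[tert-butyl(dimethyl)silyl]oxy}-3-methyl-2-methylidenecyclohexyl]-4-methyl-3-methylidene-4-[(triethylsilyl)oxy]pentan-2-one, via vinyllithium 18 (not isolated), via lithium hemiaminal 19 (not isolated)
Conditions: 17, t-BuLi (2 equiv per 17), Et2O, −78 °C; then 12, THF, −78 °C; aq. NH4Cl
Reagents that add atoms: none
Why: Bromine–lithium exchange followed by Weinreb ketone synthesis, in which the chelated tetrahedral adduct cannot add a second organolithium and collapses to the C8 ketone only on work-up, giving the 2-substituted enone without touching a stereocentre.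

Step 12
Reactants: 20 1-[(1R,3R,4R)-4-{[tert-butyl(dimethyl)silyl]oxy}-3-methyl-2-methylidenecyclohexyl]-4-methyl-3-methylidene-4-[(triethylsilyl)oxy]pentan-2-one
Product: 23 (3R,4aS,5R,6R,8aR)-6-{[tert-butyl(dimethyl)silyl]oxy}-4a,5-dimethyl-3-{2-[(triethylsilyl)oxy]propan-2-yl}-3,4,4a,5,6,7,8,8a-octahydronaphthalen-2(1H)-one, via C5 radical 21 (not isolated), via C7 radical 22 (not isolated)
Conditions: Fe(acac)3 (0.3 equiv), PhSiH3 (2.5 equiv), Na2HPO4, EtOH/HOCH2CH2OH (5:1), degassed, 0.02 M, 60 °C
Reagents that add atoms: none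
Why: The iron hydride formed from Fe(acac)3 and PhSiH3 transfers a hydrogen atom to the C14 terminus of the electron-rich exocyclic alkene, leaving a nucleophilic tertiary radical at C5, while the electron-poor enone is a poor partner for this hydridic donor. The closest known reaction type is the iron-mediated reductive olefin–enone coupling (radical conjugate addition that builds quaternary carbons), run here intramolecularly. Ring B closes by 6-endo-trig attack of C5 on the unsubstituted enone terminus C6, since the 5-exo mode would require attack at the fully substituted C7 and would give an unstabilised radical. The resulting α-keto radical at C7 is reduced and protonated by the medium to the C8 ketone. C5 is controlled by the substrate, because the tether on C10 lies on the face opposite the C4 methyl and can reach only that face through a cis-fused transition state while the C4 methyl shields the other face, so C14 ends cis to C15; C7 is set by protonation and is of no consequence. The step needs hydrogen delivery to the 1,1-disubstituted alkene only and face selectivity at the planar radical, the first secured by alkene polarity and the second by the trans C4/C10 relationship from step 7, with high dilution suppressing intermolecular addition.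

Step 13
Reactants: 23 (3R,4aS,5R,6R,8aR)-6-{[tert-butyl(dimethyl)silyl]oxy}-4a,5-dimethyl-3-{2-[(triethylsilyl)oxy]propan-2-yl}-3,4,4a,5,6,7,8,8a-octahydronaphthalen-2(1H)-one
Product: 25 (4aR,5R,6R)-6-{[tert-butyl(dimethyl)silyl]oxy}-4a,5-dimethyl-3-{2-[(triethylsilyl)oxy]propan-2-yl}-5,6,7,8-tetrahydronaphthalen-2(4aH)-one, via enone 24 (not isolated)
Conditions: IBX (4 equiv), 4-methoxypyridine N-oxide (4 equiv), DMSO, 25 → 55 °C
Reagents that add atoms: none
Why: IBX dehydrogenation of a ketone through its enol, first toward C9/C10 and then toward C7/C6, should stop at the cross-conjugated dienone because quaternary C5 blocks aromatisation; it removes the stereocentres at C10 and C7 and leaves C3, C4 and C5 untouched.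

Step 14
Reactants: 25 (4aR,5R,6R)-6-{[tert-butyl(dimethyl)silyl]oxy}-4a,5-dimethyl-3-{2-[(triethylsilyl)oxy]propan-2-yl}-5,6,7,8-tetrahydronaphthalen-2(4aH)-one
Product: 26 (4aR,5R,6R)-6-hydroxy-3-(2-hydroxypropan-2-yl)-4a,5-dimethyl-5,6,7,8-tetrahydronaphthalen-2(4aH)-one
Conditions: HF·pyridine, pyridine, THF, 0 °C → rt
Reagents that add atoms: none
Why: Fluoride-driven desilylation (Si–F bond formation) removes both silyl ethers in one operation under buffered conditions that spare the dienone and the tertiary C11 alcohol.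

Step 15
Reactants: 27 prop-2-yn-1-ol
Product: 29 (2Z)-3-iodo-2-methylprop-2-en-1-ol, via magnesium chelate 28 (not isolated)
Conditions: MeMgBr (2.5 equiv), CuI (10 mol%), THF, −10 °C → rt; then I2, −20 °C → rt; aq. NH4Cl
Reagents that add atoms: methylmagnesium bromide, C[Mg]Br; iodine, II
Why: Copper-catalysed anti-carbomagnesiation of the propargylic alkoxide puts the methyl on the internal carbon and magnesium on the terminal carbon cis to the CH2O group in a five-membered chelate, and iodinolysis with retention fixes the Z geometry.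

Step 16
Reactants: 29 (2Z)-3-iodo-2-methylprop-2-en-1-ol
Product: 30 (2Z)-3-iodo-2-methylprop-2-enoic acid
Conditions: TEMPO (cat.), NaOCl (cat.), NaClO2, MeCN/phosphate buffer (pH 6.7), 35 °C
Reagents that add atoms: sodium chlorite, [Na+].[O-]Cl=O
Why: Oxoammonium oxidation to the enal followed in the same pot by chlorite (Pinnick-type) oxidation gives the acid under near-neutral conditions that should not isomerise the Z alkene.

Step 17
Reactants: 30 (2Z)-3-iodo-2-methylprop-2-enoic acid
Product: 31 (2Z)-2-methyl-3-(methylsulfanyl)prop-2-enoic acid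
Conditions: NaSMe (2.2 equiv), CuI (10 mol%), 1,10-phenanthroline (20 mol%), DMF, 60 °C; then 1 M HCl
Reagents that add atoms: sodium methanethiolate, C[S-].[Na+]
Why: Copper-catalysed vinylic C–S coupling of a β-iodoacrylate (equivalently an addition–elimination at the β-carbon) proceeds with retention of alkene geometry, so sulfur ends cis to the carboxyl group.

Step 18
Reactants: 31 (2Z)-2-methyl-3-(methylsulfanyl)prop-2-enoic acid; 26 (4aR,5R,6R)-6-hydroxy-3-(2-hydroxypropan-2-yl)-4a,5-dimethyl-5,6,7,8-tetrahydronaphthalen-2(4aH)-one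
Product: 33 (1R,2R,8aR)-7-(2-hydroxypropan-2-yl)-1,8a-dimethyl-6-oxo-1,2,3,4,6,8a-hexahydronaphthalen-2-yl (2Z)-2-methyl-3-(methylsulfanyl)prop-2-enoate (CNP0150028.1), via mixed anhydride 32 (not isolated)
Conditions: 31, 2,4,6-trichlorobenzoyl chloride, Et3N, THF, 0 °C → rt; then 26, DMAP, toluene, 0 °C → rt
Reagents that add atoms: none
Why: Yamaguchi esterification acylates the equatorial secondary C3 hydroxyl through the DMAP-activated mixed anhydride while the tertiary C11 hydroxyl is too hindered to react, and the low temperature is chosen to keep the Z geometry of the thioacrylate; no stereocentre is touched.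

Compound list
1 | 2-methylcyclohex-2-en-1-one | CC1=CCCCC1=O | starting material
2 | (1R)-2-methylcyclohex-2-en-1-ol | O[C@H]1C(C)=CCCC1 | intermediate
3 | ({[(1R)-2-methylcyclohex-2-en-1-yl]oxy}methyl)benzene (benzyl ether of 2) | C(c1ccccc1)O[C@H]2C(C)=CCCC2 | intermediate
4 | [(1R,2S,3R)-3-(benzyloxy)-2-methylcyclohexyl]borane (not isolated) | C(c1ccccc1)O[C@H]2[C@@H](C)[C@H](B)CCC2 | intermediate
5 | (1R,2S,3R)-3-(benzyloxy)-2-methylcyclohexan-1-ol (benzyloxy cis to methyl, hydroxyl trans to methyl) | C(c1ccccc1)O[C@H]2[C@@H](C)[C@H](O)CCC2 | intermediate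
6 | {[(1R,2R,3R)-3-(benzyloxy)-2-methylcyclohexyl]oxy}(tert-butyl)dimethylsilane | C(c1ccccc1)O[C@H]2[C@@H](C)[C@H](O[Si](C)(C)C(C)(C)C)CCC2 | intermediate
7 | (1R,2R,3R)-3-{[tert-butyl(dimethyl)silyl]oxy}-2-methylcyclohexan-1-ol | O[C@H]1[C@@H](C)[C@H](O[Si](C)(C)C(C)(C)C)CCC1 | intermediate
8 | (2S,3R)-3-{[tert-butyl(dimethyl)silyl]oxy}-2-methylcyclohexan-1-one (methyl and silyloxy trans) | O=C1[C@@H](C)[C@H](O[Si](C)(C)C(C)(C)C)CCC1 | intermediate
9 | 2-bromo-N-methoxy-N-methylacetamide | CON(C)C(=O)CBr | starting material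
10 | lithium (5R,6S)-5-{[tert-butyl(dimethyl)silyl]oxy}-6-methylcyclohex-1-en-1-olate (kinetic enolate, not isolated) | [Li]OC=1[C@@H](C)[C@H](O[Si](C)(C)C(C)(C)C)CCC=1 | intermediate
11 | N-methoxy-N-methyl-2-[(1R,3S,4R)-4-{[tert-butyl(dimethyl)silyl]oxy}-3-methyl-2-oxocyclohexyl]acetamide (arm trans to methyl) | O=C1[C@@H](C)[C@H](O[Si](C)(C)C(C)(C)C)CC[C@@H]1CC(=O)N(C)OC | intermediate
12 | 2-[(1R,3R,4R)-4-{[tert-butyl(dimethyl)silyl]oxy}-3-methyl-2-methylidenecyclohexyl]-N-methoxy-N-methylacetamide | C=C1[C@@H](C)[C@H](O[Si](C)(C)C(C)(C)C)CC[C@@H]1CC(=O)N(C)OC | intermediate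
13 | acetone | CC(C)=O | starting material
14 | bromoethene (vinyl bromide) | C=CBr | starting material
15 | 1-bromo-1-lithioethene (not isolated) | [Li]C(Br)=C | intermediate
16 | 3-bromo-2-methylbut-3-en-2-ol | C=C(Br)C(C)(C)O | intermediate
17 | [(3-bromo-2-methylbut-3-en-2-yl)oxy]triethylsilane | C=C(Br)C(C)(C)O[Si](CC)(CC)CC | intermediate
18 | {3-methyl-3-[(triethylsilyl)oxy]but-1-en-2-yl}lithium (not isolated) | [Li]C(=C)C(C)(C)O[Si](CC)(CC)CC | intermediate
19 | lithium alkoxide of the N-methoxy-N-methyl hemiaminal formed from 12 and 18 (tetrahedral adduct, either configuration at C8, not isolated) | C=C1[C@@H](C)[C@H](O[Si](C)(C)C(C)(C)C)CC[C@@H]1CC(O[Li])(N(C)OC)C(=C)C(C)(C)O[Si](CC)(CC)CC | intermediate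
20 | 1-[(1R,3R,4R)-4-{[tert-butyl(dimethyl)silyl]oxy}-3-methyl-2-methylidenecyclohexyl]-4-methyl-3-methylidene-4-[(triethylsilyl)oxy]pentan-2-one (cyclisation precursor) | C=C1[C@@H](C)[C@H](O[Si](C)(C)C(C)(C)C)CC[C@@H]1CC(=O)C(=C)C(C)(C)O[Si](CC)(CC)CC | intermediate
21 | tertiary C5 radical formed from 20 by hydrogen-atom addition to C14 (not isolated) | C[C]1[C@@H](C)[C@H](O[Si](C)(C)C(C)(C)C)CC[C@@H]1CC(=O)C(=C)C(C)(C)O[Si](CC)(CC)CC | intermediate
22 | C7 α-keto radical of the cis-fused decalin after 6-endo closure (not isolated) | CC(C)(C)[Si](C)(C)O[C@@H]1CC[C@@H]2CC(=O)[C](C(C)(C)O[Si](CC)(CC)CC)C[C@]2(C)[C@H]1C | intermediate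
23 | (3R,4aS,5R,6R,8aR)-6-{[tert-butyl(dimethyl)silyl]oxy}-4a,5-dimethyl-3-{2-[(triethylsilyl)oxy]propan-2-yl}-3,4,4a,5,6,7,8,8a-octahydronaphthalen-2(1H)-one (cis-fused decalin-8-one) | CC(C)(C)[Si](C)(C)O[C@@H]1CC[C@@H]2CC(=O)[C@@H](C(C)(C)O[Si](CC)(CC)CC)C[C@]2(C)[C@H]1C | intermediate
24 | (3R,4aR,5R,6R)-6-{[tert-butyl(dimethyl)silyl]oxy}-4a,5-dimethyl-3-{2-[(triethylsilyl)oxy]propan-2-yl}-4,4a,5,6,7,8-hexahydronaphthalen-2(3H)-one (C9=C10 enone, not isolated) | CC(C)(C)[Si](C)(C)O[C@@H]1CCC2=CC(=O)[C@@H](C(C)(C)O[Si](CC)(CC)CC)C[C@]2(C)[C@H]1C | intermediate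
25 | (4aR,5R,6R)-6-{[tert-butyl(dimethyl)silyl]oxy}-4a,5-dimethyl-3-{2-[(triethylsilyl)oxy]propan-2-yl}-5,6,7,8-tetrahydronaphthalen-2(4aH)-one (C6=C7, C9=C10 dienone) | CC(C)(C)[Si](C)(C)O[C@@H]1CCC2=CC(=O)C(C(C)(C)O[Si](CC)(CC)CC)=C[C@]2(C)[C@H]1C | intermediate
26 | (4aR,5R,6R)-6-hydroxy-3-(2-hydroxypropan-2-yl)-4a,5-dimethyl-5,6,7,8-tetrahydronaphthalen-2(4aH)-one | O[C@@H]1CCC2=CC(=O)C(C(C)(C)O)=C[C@]2(C)[C@H]1C | intermediate
27 | prop-2-yn-1-ol | C#CCO | starting material
28 | 4-methyl-2,5-dihydro-1,2-oxamagnesole (chelated Z-alkenylmagnesium alkoxide, not isolated) | CC1=C[Mg]OC1 | intermediate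
29 | (2Z)-3-iodo-2-methylprop-2-en-1-ol | I/C=C(/C)CO | intermediate
30 | (2Z)-3-iodo-2-methylprop-2-enoic acid | I/C=C(/C)C(=O)O | intermediate
31 | (2Z)-2-methyl-3-(methylsulfanyl)prop-2-enoic acid | CS/C=C(/C)C(=O)O | intermediate
32 | (2Z)-2-methyl-3-(methylsulfanyl)prop-2-enoic 2,4,6-trichlorobenzoic anhydride (not isolated) | CS/C=C(/C)C(=O)OC(=O)c1c(Cl)cc(Cl)cc1Cl | intermediate
33 | (1R,2R,8aR)-7-(2-hydroxypropan-2-yl)-1,8a-dimethyl-6-oxo-1,2,3,4,6,8a-hexahydronaphthalen-2-yl (2Z)-2-methyl-3-(methylsulfanyl)prop-2-enoate (CNP0150028.1) | CS/C=C(/C)C(=O)O[C@@H]1CCC2=CC(=O)C(C(C)(C)O)=C[C@]2(C)[C@H]1C | target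

Total step count: 18
Longest linear sequence: 13 steps (steps 1–8, 11–14 and 18); steps 9–10 and 15–17 are side branches.

Steps most likely to fail

Step 12. The C5 radical may pick up a second hydrogen atom before it cyclises, or hydrogen may be delivered to the enone terminus, so that ring B does not close cleanly. The fallback generates the same radical from a C–O bond with a hydrogen donor whose concentration is kept low by slow addition. It sets out from 12: Mukaiyama hydration (Co(acac)2, PhSiH3, O2, iPrOH) should give the tertiary C5 alcohol F1, whose C5 configuration is immaterial. Excess vinyllithium 18 at −78 °C should convert its Weinreb amide into the hydroxy enone F2. Methyl chlorooxoacetate with DMAP and Et3N should give the tertiary methyl oxalate F3. Slow addition of Bu3SnH with AIBN in benzene at 80 °C (Barton-type C–O homolysis followed by Giese cyclisation) should release radical 21, which closes ring B as in the main route and is reduced by the stannane. The route is rejoined at 23.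

Step 13. The second dehydrogenation on the hindered C7 side may stall, or the tertiary silyloxy group on C11 may be lost by β-elimination under the warm, mildly acidic conditions. The fallback introduces the two double bonds one at a time at low temperature. It sets out from 23: LiN(iPr)2 and Me3SiCl at −78 °C should give the kinetic trimethylsilyl enol ether F4 (C8=C9), and Pd(OAc)2 in MeCN (Saegusa–Ito oxidation) should give enone 24, now isolated. Deprotonation of 24 at C7 with LiN(iPr)2 and trapping with PhSeCl should give the α-phenylselenide F5. H2O2 with pyridine at 0 °C should trigger selenoxide syn-elimination, which can run only toward C6 because C11 carries no hydrogen. The route is rejoined at 25.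

Step 7. Proton transfer between the enolate and the product or the bromoamide may erode regiocontrol, and the face selectivity at C10 may be incomplete; the trans C4/C10 relationship is what steers step 12. The fallback forms the C10–C9 bond by a sigmatropic shift instead of an alkylation. It sets out from 8: LiN(iPr)2 then PhNTf2 should give the kinetic enol triflate F6. Pd(OAc)2/PPh3, CO, MeOH and Et3N should give the unsaturated methyl ester F7, and iBu2AlH should reduce it to the allylic alcohol F8. Johnson–Claisen rearrangement (MeC(OEt)3, cat. propionic acid, 140 °C) should give the ethyl ester F9, creating the exocyclic methylene and the C10–C9 bond on the face anti to the pseudoaxial C4 methyl. MeNHOMe·HCl with iPrMgCl should convert F9 into the Weinreb amide. The route is rejoined at 12.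

Further compounds
F1 | step 12 | 2-[(1R,3S,4R)-4-{[tert-butyl(dimethyl)silyl]oxy}-2-hydroxy-2,3-dimethylcyclohexyl]-N-methoxy-N-methylacetamide (tertiary C5 alcohol, either C5 epimer) | CC1(O)[C@@H](C)[C@H](O[Si](C)(C)C(C)(C)C)CC[C@@H]1CC(=O)N(C)OC
F2 | step 12 | 1-[(1R,3S,4R)-4-{[tert-butyl(dimethyl)silyl]oxy}-2-hydroxy-2,3-dimethylcyclohexyl]-4-methyl-3-methylidene-4-[(triethylsilyl)oxy]pentan-2-one (either C5 epimer) | CC1(O)[C@@H](C)[C@H](O[Si](C)(C)C(C)(C)C)CC[C@@H]1CC(=O)C(=C)C(C)(C)O[Si](CC)(CC)CC
F3 | step 12 | methyl oxalate ester of F2 at the tertiary C5 hydroxyl (either C5 epimer) | COC(=O)C(=O)OC1(C)[C@@H](C)[C@H](O[Si](C)(C)C(C)(C)C)CC[C@@H]1CC(=O)C(=C)C(C)(C)O[Si](CC)(CC)CC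
F4 | step 13 | trimethylsilyl enol ether of 23 with the C8=C9 double bond | CC(C)(C)[Si](C)(C)O[C@@H]1CC[C@@H]2C=C(O[Si](C)(C)C)[C@@H](C(C)(C)O[Si](CC)(CC)CC)C[C@]2(C)[C@H]1C
F5 | step 13 | 3-(phenylselanyl) derivative of enone 24 (selenium on C7, either C7 epimer) | CC(C)(C)[Si](C)(C)O[C@@H]1CCC2=CC(=O)C([Se]c3ccccc3)(C(C)(C)O[Si](CC)(CC)CC)C[C@]2(C)[C@H]1C
F6 | step 7 | (5R,6S)-5-{[tert-butyl(dimethyl)silyl]oxy}-6-methylcyclohex-1-en-1-yl trifluoromethanesulfonate | FC(F)(F)S(=O)(=O)OC=1[C@@H](C)[C@H](O[Si](C)(C)C(C)(C)C)CCC=1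
F7 | step 7 | methyl (5R,6R)-5-{[tert-butyl(dimethyl)silyl]oxy}-6-methylcyclohex-1-ene-1-carboxylate | COC(=O)C=1[C@@H](C)[C@H](O[Si](C)(C)C(C)(C)C)CCC=1
F8 | step 7 | [(5R,6R)-5-{[tert-butyl(dimethyl)silyl]oxy}-6-methylcyclohex-1-en-1-yl]methanol | OCC=1[C@@H](C)[C@H](O[Si](C)(C)C(C)(C)C)CCC=1
F9 | step 7 | ethyl 2-[(1R,3R,4R)-4-{[tert-butyl(dimethyl)silyl]oxy}-3-methyl-2-methylidenecyclohexyl]acetate | C=C1[C@@H](C)[C@H](O[Si](C)(C)C(C)(C)C)CC[C@@H]1CC(=O)OCC
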